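## Retrosynthetic overview
1. 31 comes from desilylation of 30. 30 comes from a one-pot axial-selective reduction and O-acylation of NH amino ketone 26 (sets C3). 26 is the thermodynamic C2 epimer of the L-alanine-derived ketone 25.
2. The cis-decahydroquinoline 23 comes from convex-face hydrogenation of amido-cyclohexadiene 22 (sets C8a).
3. The carbocycle of 22 comes from a thermal disrotatory 6π-electrocyclisation of amidotriene 21, which forms C4a–C5 and sets C4a and C5.
4. 21 comes from Z-semihydrogenation of dienyne 20. 20 is the Sonogashira product of lactam enol phosphate 19 (Boc-L-alaninal plus propionate homoenolate) and enyne 9 (from (R)-2-propyloxirane).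
5. Ring order: piperidine first (lactam 16), carbocycle second (22).

Assumption: 1, 2, 7, 10, 11 and 27 are purchased (2 and 11 as THF solutions). Compounds 1 and 10 are the only chiral purchases.

## Route

Step 1
Reactants: 1 (R)-2-propyloxirane; 2 pent-4-en-1-ylmagnesium bromide
Product: 3 (4R)-dec-9-en-4-ol
Conditions: CuI (10 mol %), THF, −30 → 0 °C; then H2O
Reagents that add atoms: none
Why: Cu-catalysed SN2 epoxide opening occurs at the unsubstituted carbon, so the purchased carbinol centre (future C5′, R) is untouched.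

Step 2
Reactants: 3 (4R)-dec-9-en-4-ol
Product: 4 tert-butyl{[(4R)-dec-9-en-4-yl]oxy}dimethylsilane
Conditions: TBSCl, imidazole, DMF, rt
Reagents that add atoms: tert-butyldimethylsilyl chloride, CC(C)(C)[Si](C)(C)Cl
Why: Standard silyl ether protection of the only hydroxyl group, with no change at the stereocentre.

Step 3
Reactants: 4 tert-butyl{[(4R)-dec-9-en-4-yl]oxy}dimethylsilane
Product: 6 (6R)-6-{[tert-butyl(dimethyl)silyl]oxy}nonanal, via secondary ozonide 5 (not isolated)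
Conditions: O3, CH2Cl2, −78 °C; then PPh3, → rt
Reagents that add atoms: ozone, [O-][O+]=O
Why: Ozonolysis ([3+2], cycloreversion, [3+2]) with reductive work-up cleaves the only alkene to the aldehyde.

Step 4
Reactants: 6 (6R)-6-{[tert-butyl(dimethyl)silyl]oxy}nonanal; 7 diethyl [3-(trimethylsilyl)prop-2-yn-1-yl]phosphonate
Product: 9 (3E,9R)-9-{[tert-butyl(dimethyl)silyl]oxy}dodec-3-en-1-yne, via C-silyl enyne 8 (not isolated)
Conditions: 7, NaHMDS, THF, −78 °C; add 6, → 0 °C; then K2CO3 (cat.), MeOH, rt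
Reagents that add atoms: none
Why: Horner–Wadsworth–Emmons olefination with the propargyl phosphonate gives the E-enyne, and methanolysis removes only the C–SiMe3 group.

Step 5
Reactants: 10 tert-butyl [(2S)-1-oxopropan-2-yl]carbamate (Boc-L-alaninal); 11 (3-ethoxy-3-oxopropyl)zinc bromide
Product: 14 tert-butyl {(1S)-1-[(2S)-5-oxooxolan-2-yl]ethyl}carbamate, via titanium homoenolate 12 (not isolated), via hydroxy ester 13 (not isolated)
Conditions: 11, ClTi(OiPr)3, THF/CH2Cl2, −20 °C; add 10, → 0 °C; aq work-up; crude, AcOH (cat.), PhMe, 80 °C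
Reagents that add atoms: none
Why: Homoenolate addition through the Ti chelate of aldehyde and carbamate (Cram-chelate control) gives the syn (S,S) amino alcohol, which lactonises.

Step 6
Reactants: 14 tert-butyl {(1S)-1-[(2S)-5-oxooxolan-2-yl]ethyl}carbamate
Product: 16 (5S,6S)-5-hydroxy-6-methylpiperidin-2-one, via amino lactone 15 (not isolated)
Conditions: TFA, CH2Cl2, 0 °C → rt; concentrate; Et3N, MeOH, 60 °C
Reagents that add atoms: none
Why: After Boc acidolysis the free amine attacks the γ-lactone, and this lactone-to-lactam transacylation gives the more stable δ-lactam without touching either stereocentre.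

Step 7
Reactants: 16 (5S,6S)-5-hydroxy-6-methylpiperidin-2-one
Product: 17 (5S,6S)-5-(benzyloxy)-6-methylpiperidin-2-one
Conditions: BnOC(=NH)CCl3, TfOH (5 mol %), CH2Cl2/cyclohexane, 0 °C → rt
Reagents that add atoms: benzyl 2,2,2-trichloroacetimidate, N=C(OCc1ccccc1)C(Cl)(Cl)Cl
Why: Acid-catalysed imidate benzylation alkylates the alcohol and not the weakly nucleophilic lactam NH.

Step 8
Reactants: 17 (5S,6S)-5-(benzyloxy)-6-methylpiperidin-2-one
Product: 18 tert-butyl (2S,3S)-3-(benzyloxy)-2-methyl-6-oxopiperidine-1-carboxylate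
Conditions: Boc2O, DMAP (20 mol %), MeCN, rt
Reagents that add atoms: di-tert-butyl dicarbonate, CC(C)(C)OC(=O)OC(=O)OC(C)(C)C
Why: DMAP-catalysed N-acylation activates the lactam for enolisation and introduces the A(1,3) strain that holds the C2 methyl axial in later steps.

Step 9
Reactants: 18 tert-butyl (2S,3S)-3-(benzyloxy)-2-methyl-6-oxopiperidine-1-carboxylate
Product: 19 tert-butyl (2S,3S)-3-(benzyloxy)-6-[(diphenoxyphosphoryl)oxy]-2-methyl-3,4-dihydro-2H-pyridine-1-carboxylate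
Conditions: KHMDS, THF, −78 °C; (PhO)2P(O)Cl
Reagents that add atoms: diphenyl chlorophosphate, O=P(Cl)(Oc1ccccc1)Oc1ccccc1
Why: O-phosphorylation of the imide-type enolate gives the stable lactam-derived enol phosphate, and the γ-benzyloxy group cannot β-eliminate.

Step 10
Reactants: 19 enol phosphate; 9 (3E,9R)-9-{[tert-butyl(dimethyl)silyl]oxy}dodec-3-en-1-yne
Product: 20 tert-butyl (2S,3S)-3-(benzyloxy)-6-[(3E,9R)-9-{[tert-butyl(dimethyl)silyl]oxy}dodec-3-en-1-yn-1-yl]-2-methyl-3,4-dihydro-2H-pyridine-1-carboxylate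
Conditions: PdCl2(PPh3)2 (5 mol %), CuI (10 mol %), Et3N, CHCl3, 55 °C
Reagents that add atoms: none
Why: Sonogashira coupling of N-Boc lactam enol phosphates with terminal alkynes is established and joins both fragments with every carbon of the core in place.

Step 11
Reactants: 20 dienyne
Product: 22 tert-butyl (2S,3S,4aS,5S)-3-(benzyloxy)-5-[(5R)-5-{[tert-butyl(dimethyl)silyl]oxy}octyl]-2-methyl-3,4,4a,5-tetrahydroquinoline-1(2H)-carboxylate, via amidotriene 21 (not isolated)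
Conditions: H2 (1 atm), Lindlar cat., quinoline, PhMe, rt; filter; then 110 °C, Ar, BHT (cat.)
Reagents that add atoms: none
Why: Syn semihydrogenation gives the Z-alkene, and the E,Z,E-type triene closes by thermal disrotatory 6π-electrocyclisation, which places C4 and the side chain cis (H4a/H5 cis) by orbital symmetry, while the A(1,3)-enforced axial C2 methyl fixes the half-chair so the new C4a–C5 bond develops pseudo-equatorially on the methyl face (4aS,5S).

Step 12
Reactants: 22 amido-cyclohexadiene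
Product: 23 tert-butyl (2S,3S,4aS,5S,8aR)-5-[(5R)-5-{[tert-butyl(dimethyl)silyl]oxy}octyl]-3-hydroxy-2-methyloctahydroquinoline-1(2H)-carboxylate
Conditions: H2 (4 atm), Pd(OH)2/C, EtOAc/EtOH, rt
Reagents that add atoms: none
Why: Heterogeneous syn hydrogenation from the convex face, opposite both the axial C2 methyl and the C5 chain, sets 8aR (cis ring fusion), and the same catalyst hydrogenolyses the benzyl ether.

Step 13
Reactants: 23 N-Boc alcohol
Product: 24 tert-butyl (2S,4aS,5S,8aR)-5-[(5R)-5-{[tert-butyl(dimethyl)silyl]oxy}octyl]-2-methyl-3-oxooctahydroquinoline-1(2H)-carboxylate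
Conditions: Dess–Martin periodinane, CH2Cl2, rt
Reagents that add atoms: none
Why: Neutral Dess–Martin oxidation of the only free alcohol tolerates Boc and TBS and makes C2–H enolisable.

Step 14
Reactants: 24 N-Boc ketone
Product: 26 (2R,4aS,5S,8aR)-5-[(5R)-5-{[tert-butyl(dimethyl)silyl]oxy}octyl]-2-methyloctahydroquinolin-3(2H)-one, via (2S)-amino ketone 25 (not isolated)
Conditions: TMSOTf, 2,6-lutidine, CH2Cl2, 0 °C; then K2CO3, MeOH, rt, 12 h
Reagents that add atoms: none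
Why: Silyl-triflate Boc cleavage spares the TBS ether, and base-mediated enolisation then epimerises C2 thermodynamically, because in the NH series the all-cis C5 chain locks the chair with C8 axial, so the 2S methyl is syn-diaxial and converts to the equatorial 2R epimer.

Step 15
Reactants: 27 (E)-oct-2-enoic acid
Product: 28 (E)-oct-2-enoyl chloride
Conditions: (COCl)2, DMF (cat.), CH2Cl2, 0 °C → rt
Reagents that add atoms: oxalyl chloride, O=C(Cl)C(=O)Cl
Why: Vilsmeier-type acid chloride formation under mild conditions keeps the E-alkene intact.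

Step 16
Reactants: 26 (2R)-amino ketone; 28 (E)-oct-2-enoyl chloride
Product: 30 (2R,3R,4aS,5S,8aR)-5-[(5R)-5-{[tert-butyl(dimethyl)silyl]oxy}octyl]-2-methyldecahydroquinolin-3-yl (2E)-oct-2-enoate, via lithium alkoxide 29 (not isolated)
Conditions: L-Selectride (1.0 equiv), THF, −78 °C; then 28 (1.05 equiv), −78 → 0 °C; H2O
Reagents that add atoms: none
Why: The bulky hydride attacks the 3-ketone equatorially to give the axial (3R) alkoxide cis to the equatorial C2 methyl, and this alkoxide outcompetes the hindered 2,6-disubstituted NH in nucleophilic acyl substitution.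

Step 17
Reactants: 30 silyl ether
Product: 31 (2R,3R,4aS,5S,8aR)-5-[(5R)-5-hydroxyoctyl]-2-methyldecahydroquinolin-3-yl (2E)-oct-2-enoate (target)
Conditions: HF·pyridine, THF, 0 °C → rt; aq NaHCO3
Reagents that add atoms: none
Why: Fluoride-mediated desilylation removes the last protecting group without affecting the enoate, the amine or any stereocentre.

## Compound list
1 | (R)-2-propyloxirane | CCC[C@@H]1CO1 | starting material
2 | pent-4-en-1-ylmagnesium bromide | C=CCCC[Mg]Br | starting material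
3 | (4R)-dec-9-en-4-ol | C=CCCCC[C@H](O)CCC | intermediate
4 | tert-butyl{[(4R)-dec-9-en-4-yl]oxy}dimethylsilane | C=CCCCC[C@H](O[Si](C)(C)C(C)(C)C)CCC | intermediate
5 | secondary ozonide (3-substituted 1,2,4-trioxolane) of 4 | C1OOC(CCCC[C@H](O[Si](C)(C)C(C)(C)C)CCC)O1 | intermediate
6 | (6R)-6-{[tert-butyl(dimethyl)silyl]oxy}nonanal | O=CCCCC[C@H](O[Si](C)(C)C(C)(C)C)CCC | intermediate
7 | diethyl [3-(trimethylsilyl)prop-2-yn-1-yl]phosphonate | CCOP(=O)(CC#C[Si](C)(C)C)OCC | starting material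
8 | (3E,9R)-9-(TBS-oxy)-1-(trimethylsilyl)dodec-3-en-1-yne | C[Si](C)(C)C#C/C=C/CCCC[C@H](O[Si](C)(C)C(C)(C)C)CCC | intermediate
9 | (3E,9R)-9-(TBS-oxy)dodec-3-en-1-yne | C#C/C=C/CCCC[C@H](O[Si](C)(C)C(C)(C)C)CCC | intermediate
10 | tert-butyl [(2S)-1-oxopropan-2-yl]carbamate | C[C@H](NC(=O)OC(C)(C)C)C=O | starting material
11 | (3-ethoxy-3-oxopropyl)zinc bromide | CCOC(=O)CC[Zn]Br | starting material
12 | (3-ethoxy-3-oxopropyl)tri(propan-2-yloxy)titanium | CCOC(=O)CC[Ti](OC(C)C)(OC(C)C)OC(C)C | intermediate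
13 | ethyl (4S,5S)-5-[(tert-butoxycarbonyl)amino]-4-hydroxyhexanoate | CCOC(=O)CC[C@H](O)[C@H](C)NC(=O)OC(C)(C)C | intermediate
14 | tert-butyl {(1S)-1-[(2S)-5-oxooxolan-2-yl]ethyl}carbamate | C[C@H](NC(=O)OC(C)(C)C)[C@@H]1CCC(=O)O1 | intermediate
15 | (5S)-5-[(1S)-1-aminoethyl]oxolan-2-one | C[C@H](N)[C@@H]1CCC(=O)O1 | intermediate
16 | (5S,6S)-5-hydroxy-6-methylpiperidin-2-one | C[C@@H]1NC(=O)CC[C@@H]1O | intermediate
17 | (5S,6S)-5-(benzyloxy)-6-methylpiperidin-2-one | C[C@@H]1NC(=O)CC[C@@H]1OCc1ccccc1 | intermediate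
18 | tert-butyl (2S,3S)-3-(benzyloxy)-2-methyl-6-oxopiperidine-1-carboxylate | C[C@@H]1N(C(=O)OC(C)(C)C)C(=O)CC[C@@H]1OCc1ccccc1 | intermediate
19 | tert-butyl (2S,3S)-3-(benzyloxy)-6-[(diphenoxyphosphoryl)oxy]-2-methyl-3,4-dihydro-2H-pyridine-1-carboxylate | C[C@@H]1N(C(=O)OC(C)(C)C)C(OP(=O)(Oc2ccccc2)Oc2ccccc2)=CC[C@@H]1OCc1ccccc1 | intermediate
20 | dienyne: 6-[(3E,9R)-9-(TBS-oxy)dodec-3-en-1-yn-1-yl] enecarbamate (2S,3S) | C[C@@H]1N(C(=O)OC(C)(C)C)C(C#C/C=C/CCCC[C@H](O[Si](C)(C)C(C)(C)C)CCC)=CC[C@@H]1OCc1ccccc1 | intermediate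
21 | amidotriene: 6-[(1Z,3E,9R)-9-(TBS-oxy)dodeca-1,3-dien-1-yl] enecarbamate (2S,3S) | C[C@@H]1N(C(=O)OC(C)(C)C)C(/C=C\C=C\CCCC[C@H](O[Si](C)(C)C(C)(C)C)CCC)=CC[C@@H]1OCc1ccccc1 | intermediate
22 | tert-butyl (2S,3S,4aS,5S)-3-(benzyloxy)-5-[(5R)-5-(TBS-oxy)octyl]-2-methyl-3,4,4a,5-tetrahydroquinoline-1(2H)-carboxylate | O(Cc1ccccc1)[C@H]1C[C@H]2[C@@H](CCCC[C@H](O[Si](C)(C)C(C)(C)C)CCC)C=CC=C2N(C(=O)OC(C)(C)C)[C@H]1C | intermediate
23 | tert-butyl (2S,3S,4aS,5S,8aR)-5-[(5R)-5-(TBS-oxy)octyl]-3-hydroxy-2-methyloctahydroquinoline-1(2H)-carboxylate | O[C@H]1C[C@H]2[C@@H](CCCC[C@H](O[Si](C)(C)C(C)(C)C)CCC)CCC[C@H]2N(C(=O)OC(C)(C)C)[C@H]1C | intermediate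
24 | tert-butyl (2S,4aS,5S,8aR)-5-[(5R)-5-(TBS-oxy)octyl]-2-methyl-3-oxooctahydroquinoline-1(2H)-carboxylate | O=C1C[C@H]2[C@@H](CCCC[C@H](O[Si](C)(C)C(C)(C)C)CCC)CCC[C@H]2N(C(=O)OC(C)(C)C)[C@H]1C | intermediate
25 | (2S,4aS,5S,8aR)-5-[(5R)-5-(TBS-oxy)octyl]-2-methyloctahydroquinolin-3(2H)-one | O=C1C[C@H]2[C@@H](CCCC[C@H](O[Si](C)(C)C(C)(C)C)CCC)CCC[C@H]2N[C@H]1C | intermediate
26 | (2R,4aS,5S,8aR)-5-[(5R)-5-(TBS-oxy)octyl]-2-methyloctahydroquinolin-3(2H)-one | O=C1C[C@H]2[C@@H](CCCC[C@H](O[Si](C)(C)C(C)(C)C)CCC)CCC[C@H]2N[C@@H]1C | intermediate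
27 | (E)-oct-2-enoic acid | CCCCC/C=C/C(=O)O | starting material
28 | (E)-oct-2-enoyl chloride | CCCCC/C=C/C(=O)Cl | intermediate
29 | lithium (2R,3R,4aS,5S,8aR)-5-[(5R)-5-(TBS-oxy)octyl]-2-methyldecahydroquinolin-3-olate | [Li+].[O-][C@@H]1C[C@H]2[C@@H](CCCC[C@H](O[Si](C)(C)C(C)(C)C)CCC)CCC[C@H]2N[C@@H]1C | intermediate
30 | (2R,3R,4aS,5S,8aR)-5-[(5R)-5-(TBS-oxy)octyl]-2-methyldecahydroquinolin-3-yl (2E)-oct-2-enoate | CCCCC/C=C/C(=O)O[C@@H]1C[C@H]2[C@@H](CCCC[C@H](O[Si](C)(C)C(C)(C)C)CCC)CCC[C@H]2N[C@@H]1C | intermediate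
31 | (2R,3R,4aS,5S,8aR)-5-[(5R)-5-hydroxyoctyl]-2-methyldecahydroquinolin-3-yl (2E)-oct-2-enoate | CCCCC/C=C/C(=O)O[C@@H]1C[C@H]2[C@@H](CCCC[C@H](O)CCC)CCC[C@H]2N[C@@H]1C | target

## Step count and risks
Total steps: 17. Longest linear sequence: 12 (10 → 31 through steps 5–14, 16 and 17).

**Step 11.** The risks are over-reduction or poor Z-selectivity on the conjugated dienyne, and losses on heating. The fallback sets out from enyne 9 and enol phosphate 19 and avoids alkyne reduction on the coupled material.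
- Rh-catalysed trans-hydroboration of 9 ([Rh(cod)Cl]2, P(iPr)3, Et3N, pinacolborane) gives the (1Z,3E)-dienyl pinacolboronate F1.
- Suzuki–Miyaura coupling of F1 with 19 (PdCl2(dppf), aq Cs2CO3, THF, 50 °C) delivers the triene with the Z-geometry already in place.
- The route is rejoined at 21, which is heated as before.

**Step 12.** The risks are Pd-induced aromatisation of the cyclohexadiene and erosion of facial selectivity at C8a. The fallback sets out from 22 and replaces surface hydrogenation at C8a by a stereoelectronically controlled hydride addition.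
- TMSOTf/2,6-lutidine followed by MeOH removes the Boc group, and the NH dienamine tautomerises to the conjugated cyclic imine F2.
- Luche-type 1,2-reduction (NaBH4, CeCl3, MeOH, −78 °C) adds hydride axially, anti to the axial C4a–C5 bond, and gives the 8aR allylic amine F3.
- Boc2O gives the carbamate F4. H2 over Pd(OH)2/C then only has to saturate one isolated alkene and cleave the benzyl ether.
- The route is rejoined at 23.

**Step 16.** The risks are competing N-acylation and conjugate reduction by residual hydride in the one-pot reduction/acylation. The fallback sets out from 26 and separates the events under N-protection.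
- L-Selectride followed by water gives the amino alcohol F5, and Boc2O gives the N-Boc amino alcohol F6.
- Steglich esterification of F6 with acid 27 (DCC, DMAP) gives the N-Boc ester F7.
- TFA/H2O (9:1) in CH2Cl2 removes Boc and TBS together, and the route is rejoined at 31.

## Further compounds
F1 | step 11 | 2-[(1Z,3E,9R)-9-{[tert-butyl(dimethyl)silyl]oxy}dodeca-1,3-dien-1-yl]-4,4,5,5-tetramethyl-1,3,2-dioxaborolane | CC1(C)OB(/C=C\C=C\CCCC[C@H](O[Si](C)(C)C(C)(C)C)CCC)OC1(C)C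
F2 | step 12 | (2S,3S,4aS,5S)-3-(benzyloxy)-5-[(5R)-5-(TBS-oxy)octyl]-2-methyl-2,3,4,4a,5,6-hexahydroquinoline | O(Cc1ccccc1)[C@H]1C[C@H]2[C@@H](CCCC[C@H](O[Si](C)(C)C(C)(C)C)CCC)CC=CC2=N[C@H]1C
F3 | step 12 | (2S,3S,4aS,5S,8aR)-3-(benzyloxy)-5-[(5R)-5-(TBS-oxy)octyl]-2-methyl-1,2,3,4,4a,5,6,8a-octahydroquinoline | O(Cc1ccccc1)[C@H]1C[C@H]2[C@@H](CCCC[C@H](O[Si](C)(C)C(C)(C)C)CCC)CC=C[C@H]2N[C@H]1C
F4 | step 12 | tert-butyl (2S,3S,4aS,5S,8aR)-3-(benzyloxy)-5-[(5R)-5-(TBS-oxy)octyl]-2-methyl-3,4,4a,5,6,8a-hexahydroquinoline-1(2H)-carboxylate | O(Cc1ccccc1)[C@H]1C[C@H]2[C@@H](CCCC[C@H](O[Si](C)(C)C(C)(C)C)CCC)CC=C[C@H]2N(C(=O)OC(C)(C)C)[C@H]1C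
F5 | step 16 | (2R,3R,4aS,5S,8aR)-5-[(5R)-5-(TBS-oxy)octyl]-2-methyldecahydroquinolin-3-ol | O[C@@H]1C[C@H]2[C@@H](CCCC[C@H](O[Si](C)(C)C(C)(C)C)CCC)CCC[C@H]2N[C@@H]1C
F6 | step 16 | tert-butyl (2R,3R,4aS,5S,8aR)-5-[(5R)-5-(TBS-oxy)octyl]-3-hydroxy-2-methyloctahydroquinoline-1(2H)-carboxylate | O[C@@H]1C[C@H]2[C@@H](CCCC[C@H](O[Si](C)(C)C(C)(C)C)CCC)CCC[C@H]2N(C(=O)OC(C)(C)C)[C@@H]1C
F7 | step 16 | tert-butyl (2R,3R,4aS,5S,8aR)-5-[(5R)-5-(TBS-oxy)octyl]-2-methyl-3-{[(2E)-oct-2-enoyl]oxy}octahydroquinoline-1(2H)-carboxylate | CCCCC/C=C/C(=O)O[C@@H]1C[C@H]2[C@@H](CCCC[C@H](O[Si](C)(C)C(C)(C)C)CCC)CCC[C@H]2N(C(=O)OC(C)(C)C)[C@@H]1C
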